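The left-handed product runs ahead of the right-handed product early in the earlier flasks. What is wanted is how far ahead it still stands after 3.0 h, reckoned as the difference of the two products over their sum.

the same everywhere: gas 11 mM (held)

| charge | left-handed substrate | right-handed substrate | temperature | remark | time |
|---|---|---|---|---|---|
| west | 0.050 M | 0.050 M | 15 °C | run made earlier |  |
| south-west | 0.075 M | 0.075 M | 50 °C | run made earlier |  |
| delta | 0.10 M | 0.10 M | 80 °C |  | 3.0 h |
| beta | 0.10 M | 0.10 M | 20 °C |  | 3.0 h |
| eta | 0.10 M | 0.10 M | 40 °C |  | 3.0 h |
| theta | 0.10 M | 0.10 M | 60 °C |  | 3.0 h |

| run | time / h | left-handed product / % | right-handed product / % |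
|---|---|---|---|
| west | 8.00 | 43.3 | 12.7 |
| west | 15.0 | 44.3 | 24.3 |
| west | 25.0 | 43.3 | 34.1 |
| west | 30.0 | 42.9 | 38.6 |
| west | 40.0 | 43.4 | 44.2 |
| west | 50.0 | 42.5 | 46.8 |
| west | 60.0 | 44.2 | 49.9 |
| south-west | 1.33 | 29.4 | 25.1 |
| south-west | 3.00 | 36.7 | 39.7 |
| south-west | 4.00 | 41.2 | 44.2 |
| south-west | 6.00 | 46.5 | 47.7 |
| south-west | 8.00 | 49.1 | 50.4 |
| south-west | 12.0 | 50.4 | 50.1 |

(standard deviation of a reading: 0.5 percentage points)
- the flask with the highest excess of left-handed product over right-handed product ("all alike" if they lie within 1.5 percentage points) (delta / beta / eta / theta / all alike)
- excess of left-handed product over right-handed product at the end, delta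
- excess of left-handed product over right-handed product at the end, beta
- excess of left-handed product over right-handed product at the end, eta
- excess of left-handed product over right-handed product at the end, theta
- reagent is single-handed; left-handed substrate and right-handed substrate are mirror images of each other, charged as a racemate, each of them at the stated concentration
- at the start none of the gas is in solution
- an excess is below zero if the other one leads
- the handed part of reagent does not stay in what it makes, so the products of the two hands are mirror images too

Suppose each substrate falls first-order in one shared pool of reagent. Then d ln c(left-handed substrate)/dt and d ln c(right-handed substrate)/dt keep a fixed ratio, and the unknown history of c(reagent) cancels on integration. In west after 8.00 h, the products imply rests of 13.4% of the left-handed and 74.6% of the right-handed substrate. The ratio of their logarithms reads 6.86; call it s, the apparent selectivity factor of this kinetic resolution. It is a reading that carries the scatter and also takes each product to stand as it was formed, an assumption that the scatter does not measure.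

The curve follows. On this reading the excess in west starts at (s−1)/(s+1), or 74.6%, while the left-handed substrate there decays at about 0.251 /h. The knee comes in west by 8.00 h, where the left-handed product stops near 43.3%. The crossing lies between 30.0 h and 40.0 h in west, but south-west has crossed by 3.00 h. The level is equal products, 50.4% and 50.1% in south-west at 12.0 h.

The reckoning here is made for beta, with west's decay carried over unchanged. It leaves 47.1% of the left-handed substrate, and the closed form turns that into an excess of 67.1%.

The forecast names beta, reading “a fast left-only burst limited by reagent”. It gives delta 0%, beta 40% (from 28% to 55%), eta −3% and theta 1%. The reckoning here lies above that beta range.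

The simulation gives beta: delta −0.117%, beta 66.6%, eta 5.13%, theta −1.52%.

    left-handed product ⇌ right-handed product (k = 7.90 × 10⁻⁶ /s, Ea = 105 kJ/mol)
    gas ⇌ reagent, rate k2*(csat - [reagent]) (kL = 0.00230 /s)
    reagent + left-handed substrate → left-handed product (k = 0.0130 /M/s, Ea = 71.0 kJ/mol)
    reagent + right-handed substrate → right-handed product (k = 0.00130 /M/s, Ea = 59.0 kJ/mol)
    (constants at 20 °C)

In beta, the left-handed substrate fell from 30.8% at 1.50 h to 17.2% at 3.00 h, while reagent stood at 0.00878 M and the products reached 31.5% and 6.32%. The rest of its own charge, 34%, is lower than reckoned, yet the apparent s turns it into an excess of 63.9%, close to the result.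

Theta read at 80 min keeps 8.1% of its left-handed substrate, for which s gives 49.9%. The flask shows 2.57%, and theta's exchange half-life between the products, 0.0691 h, is shorter than that reading time.

The readings were computed from invented constants; scatter was added.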